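**Plan**
- Retrosynthesis: ring A (the pyran) is opened at O2–C3 to the hydroxy enynone 26, C4a–C4 is cut (Sonogashira coupling on the vinylogous acyl triflate 20), and ring B is then cut at C5–C6 and C8–C8a; the aroyl ester on O7 is carried from the start.
- Enabling feature: once C4a is returned to a ketone, C5 and C8a are its two α-carbons and C8/C4a form a 1,3-diketone, while C6 (aldehyde) and C8 (ester) both sit on the quaternary C7 and cannot enolise. Ketone 16 and formyl ester 14 therefore give ring B in one aldol–Claisen [3+3] operation.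
- Forward order: aryl acid 4, then the C7 building block 14, then ring B (step 11), then the C4a–C4 alkyne (steps 12–15), and ring A last by 6-endo-dig hydroalkoxylation (steps 16–17).
- Stereochemistry: C7 comes from (S)-lactic acid by acetal-controlled enolate alkylation with retention; C6 is set in the aldol addition under control of C7; the E-propenyl group comes from (E)-1-bromoprop-1-ene.

Key step: step 11

Remark: locants such as C5, C6 and C8a are those of the 1H-isochromene skeleton of the target, ring A is the pyran and ring B the carbocycle; dione 19 is written as one enol tautomer.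

**Step 1**
Reactants: 1 2,4-dihydroxy-6-methylbenzaldehyde
Product: 2 2-hydroxy-6-methyl-4-[(triisopropylsilyl)oxy]benzaldehyde
Conditions: i-Pr3SiCl (1.05 equiv), imidazole, DMF, 0 °C
Reagents that add atoms: chlorotriisopropylsilane, CC(C)[Si](Cl)(C(C)C)C(C)C
Why: O-silylation; the 2-OH is tied up in a hydrogen bond to the formyl group, so the free and more acidic 4-OH should be silylated selectively.

**Step 2**
Reactants: 2 2-hydroxy-6-methyl-4-[(triisopropylsilyl)oxy]benzaldehyde
Product: 3 2-methoxy-6-methyl-4-[(triisopropylsilyl)oxy]benzaldehyde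
Conditions: MeI, K2CO3, dry acetone, 40 °C
Reagents that add atoms: iodomethane, CI
Why: Williamson ether synthesis on the remaining chelated phenol; the bulky triisopropylsilyl ether should tolerate carbonate in dry acetone.

**Step 3**
Reactants: 3 2-methoxy-6-methyl-4-[(triisopropylsilyl)oxy]benzaldehyde
Product: 4 2-methoxy-6-methyl-4-[(triisopropylsilyl)oxy]benzoic acid
Conditions: NaClO2, NaH2PO4, 2-methylbut-2-ene, t-BuOH/H2O, 0 → 23 °C
Reagents that add atoms: sodium chlorite, [Na+].[O-]Cl=O
Why: Pinnick oxidation of the hindered aldehyde to the acid; the alkene scavenger takes up hypochlorous acid and protects the electron-rich ring and the silyl ether.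

**Step 4**
Reactants: 5 (S)-lactic acid
Product: 6 (2S,5S)-2-tert-butyl-5-methyl-1,3-dioxolan-4-one
Conditions: t-BuCHO, TsOH·H2O (cat.), H2SO4 (cat.), pentane, reflux with water separator; crystallisation at −78 °C
Reagents that add atoms: 2,2-dimethylpropanal, CC(C)(C)C=O
Why: acid-catalysed acetalisation under thermodynamic control places tert-butyl and methyl cis; this new acetal centre later relays the lactate configuration (self-regeneration of a stereocentre).

**Step 5**
Reactants: 6 (2S,5S)-2-tert-butyl-5-methyl-1,3-dioxolan-4-one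
Product: 8 (2S,5R)-5-[(benzyloxy)methyl]-2-tert-butyl-5-methyl-1,3-dioxolan-4-one, via lithium enolate 7 (not isolated)
Conditions: LiN(i-Pr)2, THF, −78 °C; then BnOCH2Cl, −78 → −30 °C
Reagents that add atoms: benzyl chloromethyl ether, ClCOCc1ccccc1
Why: enolate alkylation; the planar enolate 7 should be attacked on the face opposite to the tert-butyl group, so CH2OBn takes the place of H with retention and fixes the future C7.

**Step 6**
Reactants: 8 (2S,5R)-5-[(benzyloxy)methyl]-2-tert-butyl-5-methyl-1,3-dioxolan-4-one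
Product: 9 methyl (2R)-3-(benzyloxy)-2-hydroxy-2-methylpropanoate
Conditions: NaOMe (cat.), MeOH, 0 → 23 °C
Reagents that add atoms: methanol, CO
Why: methoxide-catalysed transesterification of the acylal-type lactone; the hemiacetal alkoxide expels the aldehyde and the quaternary stereocentre is not touched.

**Step 7**
Reactants: 4 2-methoxy-6-methyl-4-[(triisopropylsilyl)oxy]benzoic acid; 9 methyl (2R)-3-(benzyloxy)-2-hydroxy-2-methylpropanoate
Product: 12 methyl (2R)-3-(benzyloxy)-2-methyl-2-({2-methoxy-6-methyl-4-[(triisopropylsilyl)oxy]benzoyl}oxy)propanoate, via acid chloride 10 (not isolated), via lithium alkoxide 11 (not isolated)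
Conditions: 4, (COCl)2, DMF (cat.), CH2Cl2, 0 → 23 °C, evaporate; 9, LiN(SiMe3)2, THF, −78 °C; then 10, −78 → 23 °C
Reagents that add atoms: none
Why: acylation of a tertiary lithium alkoxide by an acid chloride; the electron-rich 2,6-disubstituted aroyl chloride should react through an acylium-like transition state, and the ester, once formed, is shielded on both sides against later nucleophiles.

**Step 8**
Reactants: 12 methyl (2R)-3-(benzyloxy)-2-methyl-2-({2-methoxy-6-methyl-4-[(triisopropylsilyl)oxy]benzoyl}oxy)propanoate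
Product: 13 methyl (2R)-3-hydroxy-2-methyl-2-({2-methoxy-6-methyl-4-[(triisopropylsilyl)oxy]benzoyl}oxy)propanoate
Conditions: H2 (1 atm), Pd/C, EtOAc, 23 °C
Reagents that add atoms: none
Why: hydrogenolysis of the benzyl ether; the neutral conditions leave both esters and the aryl silyl ether alone and give the aroyl group no base or acid to move to the new primary hydroxyl.

**Step 9**
Reactants: 13 methyl (2R)-3-hydroxy-2-methyl-2-({2-methoxy-6-methyl-4-[(triisopropylsilyl)oxy]benzoyl}oxy)propanoate
Product: 14 methyl (2R)-2-methyl-2-({2-methoxy-6-methyl-4-[(triisopropylsilyl)oxy]benzoyl}oxy)-3-oxopropanoate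
Conditions: Dess–Martin periodinane, CH2Cl2, 0 → 23 °C; used at once
Reagents that add atoms: none
Why: Dess–Martin oxidation of the primary alcohol under near-neutral conditions; the aldehyde has no α-hydrogen, so C7 cannot epimerise.

**Step 10**
Reactants: 15 4-hydroxybutan-2-one
Product: 16 4-{[tert-butyl(dimethyl)silyl]oxy}butan-2-one
Conditions: t-BuMe2SiCl, imidazole, CH2Cl2, 0 °C
Reagents that add atoms: tert-butylchlorodimethylsilane, CC(C)(C)[Si](C)(C)Cl
Why: O-silylation of the primary alcohol with a base mild enough not to dehydrate the β-hydroxy ketone; C1 is thereby carried at its final oxidation level.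

**Step 11**
Reactants: 16 4-{[tert-butyl(dimethyl)silyl]oxy}butan-2-one; 14 methyl (2R)-2-methyl-2-({2-methoxy-6-methyl-4-[(triisopropylsilyl)oxy]benzoyl}oxy)-3-oxopropanoate
Product: 19 (1R,6R)-3-({[tert-butyl(dimethyl)silyl]oxy}methyl)-4,6-dihydroxy-1-methyl-2-oxocyclohex-3-en-1-yl 2-methoxy-6-methyl-4-[(triisopropylsilyl)oxy]benzoate, via lithium enolate 17 (not isolated), via lithium aldolate 18 (not isolated)
Conditions: 16, LiN(i-Pr)2 (1.05 equiv), THF, −78 °C; 14 (0.9 equiv), −78 °C; then LiN(SiMe3)2 (2.2 equiv), −78 → 0 °C; AcOH quench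
Reagents that add atoms: none
Why: The kinetic enolate 17 (deprotonation at the methyl group, C5) adds to the aldehyde carbon C6 of 14 (directed aldol addition) to give aldolate 18, LiN(SiMe3)2 then enolises the ketone towards C8a and this enolate attacks the methyl ester C8 (Claisen condensation of a δ-keto ester, the classical entry to cyclohexane-1,3-diones), so the sequence is a formal [3+3] annulation pulled forward by deprotonation of the 1,3-dione. Ring B is closed in the second event by a 6-(enolendo)-exo-trig acyl substitution. C6 is set in the aldol addition by C7: lithium should bridge the aldehyde oxygen and the ester carbonyl and the enolate should approach anti to the aroyloxy group, on the face of the C7 methyl group, which puts 6-OH cis to the 7-aroyloxy group (6R). The step needs the aldehyde to react before the ester and the two α-carbons to react in the right order: C7 is quaternary so neither carbonyl of 14 can enolise, the aldehyde is the more electrophilic carbonyl at −78 °C, a methyl ester is too poor an acyl donor for β-lactone formation from 18, kinetic deprotonation puts the first enolate on the methyl side, and only the C8a enolate has a six-membered path to C8. The di-ortho-substituted aroyl ester should be shielded against attack by the neighbouring alkoxide.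

**Step 12**
Reactants: 19 (1R,6R)-3-({[tert-butyl(dimethyl)silyl]oxy}methyl)-4,6-dihydroxy-1-methyl-2-oxocyclohex-3-en-1-yl 2-methoxy-6-methyl-4-[(triisopropylsilyl)oxy]benzoate
Product: 20 (1R,6R)-3-({[tert-butyl(dimethyl)silyl]oxy}methyl)-6-hydroxy-1-methyl-2-oxo-4-{[(trifluoromethyl)sulfonyl]oxy}cyclohex-3-en-1-yl 2-methoxy-6-methyl-4-[(triisopropylsilyl)oxy]benzoate
Conditions: PhNTf2 (1.1 equiv), Et3N, DMAP (cat.), CH2Cl2, 0 → 23 °C
Reagents that add atoms: N-phenylbis(trifluoromethanesulfonimide), O=S(=O)(N(c1ccccc1)S(=O)(=O)C(F)(F)F)C(F)(F)F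
Why: O-sulfonylation of the vinylogous acid (enol triflate formation); the enolate should be triflated at the oxygen on C4a, remote from the quaternary C7, as in vinylogous ester formation from 4,4-disubstituted cyclohexane-1,3-diones, and the reagent does not touch the neutral secondary alcohol.

**Step 13**
Reactants: 21 (E)-1-bromoprop-1-ene; 22 ethynyltrimethylsilane
Product: 23 trimethyl[(3E)-pent-3-en-1-yn-1-yl]silane
Conditions: Pd(PPh3)2Cl2 (2 mol%), CuI (4 mol%), i-Pr2NH, THF, 23 °C, closed flask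
Reagents that add atoms: none
Why: Sonogashira coupling; oxidative addition of the alkenyl bromide proceeds with retention, so the E geometry is carried into 23.

**Step 14**
Reactants: 23 trimethyl[(3E)-pent-3-en-1-yn-1-yl]silane
Product: 24 (3E)-pent-3-en-1-yne
Conditions: K2CO3 (cat.), MeOH, 0 °C; pentane/ice-water partition, dried pentane solution used directly
Reagents that add atoms: none
Why: protodesilylation of the alkynylsilane by methanolysis; the volatile enyne is kept in solution.

**Step 15**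
Reactants: 20 (1R,6R)-3-({[tert-butyl(dimethyl)silyl]oxy}methyl)-6-hydroxy-1-methyl-2-oxo-4-{[(trifluoromethyl)sulfonyl]oxy}cyclohex-3-en-1-yl 2-methoxy-6-methyl-4-[(triisopropylsilyl)oxy]benzoate; 24 (3E)-pent-3-en-1-yne
Product: 25 (1R,6R)-3-({[tert-butyl(dimethyl)silyl]oxy}methyl)-6-hydroxy-1-methyl-2-oxo-4-[(3E)-pent-3-en-1-yn-1-yl]cyclohex-3-en-1-yl 2-methoxy-6-methyl-4-[(triisopropylsilyl)oxy]benzoate
Conditions: Pd(PPh3)2Cl2 (5 mol%), CuI (10 mol%), Et3N (3 equiv), THF, 0 → 23 °C
Reagents that add atoms: none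
Why: Sonogashira coupling of a vinylogous acyl triflate, a very reactive partner for oxidative addition to zerovalent palladium at room temperature; the free hydroxyl and the silyl ethers should be tolerated.

**Step 16**
Reactants: 25 (1R,6R)-3-({[tert-butyl(dimethyl)silyl]oxy}methyl)-6-hydroxy-1-methyl-2-oxo-4-[(3E)-pent-3-en-1-yn-1-yl]cyclohex-3-en-1-yl 2-methoxy-6-methyl-4-[(triisopropylsilyl)oxy]benzoate
Product: 26 (1R,6R)-6-hydroxy-3-(hydroxymethyl)-1-methyl-2-oxo-4-[(3E)-pent-3-en-1-yn-1-yl]cyclohex-3-en-1-yl 4-hydroxy-2-methoxy-6-methylbenzoate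
Conditions: Bu4NF/AcOH (1:1, 3 equiv), THF, 0 → 23 °C
Reagents that add atoms: none
Why: fluoride-mediated desilylation removes the primary alkyl silyl ether and the aryl silyl ether together; the acetic acid buffer should prevent retro-aldol cleavage of the β-hydroxy ketone and acyl shift from O7 to O6.

**Step 17**
Reactants: 26 (1R,6R)-6-hydroxy-3-(hydroxymethyl)-1-methyl-2-oxo-4-[(3E)-pent-3-en-1-yn-1-yl]cyclohex-3-en-1-yl 4-hydroxy-2-methoxy-6-methylbenzoate
Product: 27 (6R,7R)-6-hydroxy-7-methyl-8-oxo-3-[(1E)-prop-1-en-1-yl]-5,6,7,8-tetrahydro-1H-isochromen-7-yl 4-hydroxy-2-methoxy-6-methylbenzoate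
Conditions: Ph3PAuCl (5 mol%), AgOTf (5 mol%), CH2Cl2, 0 → 23 °C
Reagents that add atoms: none
Why: gold-catalysed 6-endo-dig hydroalkoxylation (cycloisomerisation of a (Z)-2-en-4-yn-1-ol); the π-activated alkyne should be attacked by the primary hydroxyl at C3, the terminus that carries the cation-stabilising propenyl group and lies δ to the C8 ketone, and protodeauration gives the push–pull 2H-pyran, while the 6-hydroxyl cannot compete because its adduct would hold a bridgehead alkene.

**Compound list**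
1 | 2,4-dihydroxy-6-methylbenzaldehyde | Cc1cc(O)cc(O)c1C=O | starting material
2 | 2-hydroxy-6-methyl-4-[(triisopropylsilyl)oxy]benzaldehyde | Cc1cc(O[Si](C(C)C)(C(C)C)C(C)C)cc(O)c1C=O | intermediate
3 | 2-methoxy-6-methyl-4-[(triisopropylsilyl)oxy]benzaldehyde | COc1cc(O[Si](C(C)C)(C(C)C)C(C)C)cc(C)c1C=O | intermediate
4 | 2-methoxy-6-methyl-4-[(triisopropylsilyl)oxy]benzoic acid | COc1cc(O[Si](C(C)C)(C(C)C)C(C)C)cc(C)c1C(=O)O | intermediate
5 | (S)-lactic acid | C[C@H](O)C(=O)O | starting material
6 | (2S,5S)-2-tert-butyl-5-methyl-1,3-dioxolan-4-one | C[C@@H]1O[C@@H](OC1=O)C(C)(C)C | intermediate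
7 | lithium enolate of 6, lithium (2S)-2-tert-butyl-5-methyl-1,3-dioxol-4-olate | CC1=C(O[Li])O[C@@H](C(C)(C)C)O1 | intermediate (not isolated)
8 | (2S,5R)-5-[(benzyloxy)methyl]-2-tert-butyl-5-methyl-1,3-dioxolan-4-one | C[C@]1(COCc2ccccc2)O[C@@H](OC1=O)C(C)(C)C | intermediate
9 | methyl (2R)-3-(benzyloxy)-2-hydroxy-2-methylpropanoate | COC(=O)[C@](C)(O)COCc1ccccc1 | intermediate
10 | 2-methoxy-6-methyl-4-[(triisopropylsilyl)oxy]benzoyl chloride | COc1cc(O[Si](C(C)C)(C(C)C)C(C)C)cc(C)c1C(Cl)=O | intermediate (not isolated)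
11 | lithium alkoxide of 9 | COC(=O)[C@](C)(O[Li])COCc1ccccc1 | intermediate (not isolated)
12 | methyl (2R)-3-(benzyloxy)-2-methyl-2-({2-methoxy-6-methyl-4-[(triisopropylsilyl)oxy]benzoyl}oxy)propanoate | COC(=O)[C@](C)(OC(=O)c1c(C)cc(O[Si](C(C)C)(C(C)C)C(C)C)cc1OC)COCc1ccccc1 | intermediate
13 | methyl (2R)-3-hydroxy-2-methyl-2-({2-methoxy-6-methyl-4-[(triisopropylsilyl)oxy]benzoyl}oxy)propanoate | COC(=O)[C@](C)(OC(=O)c1c(C)cc(O[Si](C(C)C)(C(C)C)C(C)C)cc1OC)CO | intermediate
14 | methyl (2R)-2-methyl-2-({2-methoxy-6-methyl-4-[(triisopropylsilyl)oxy]benzoyl}oxy)-3-oxopropanoate | COC(=O)[C@](C)(OC(=O)c1c(C)cc(O[Si](C(C)C)(C(C)C)C(C)C)cc1OC)C=O | intermediate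
15 | 4-hydroxybutan-2-one | CC(=O)CCO | starting material
16 | 4-{[tert-butyl(dimethyl)silyl]oxy}butan-2-one | CC(=O)CCO[Si](C)(C)C(C)(C)C | intermediate
17 | lithium 4-{[tert-butyl(dimethyl)silyl]oxy}but-1-en-2-olate | C=C(O[Li])CCO[Si](C)(C)C(C)(C)C | intermediate (not isolated)
18 | lithium aldolate, methyl (2R,3R)-7-{[tert-butyl(dimethyl)silyl]oxy}-3-(lithiooxy)-2-methyl-2-({2-methoxy-6-methyl-4-[(triisopropylsilyl)oxy]benzoyl}oxy)-5-oxoheptanoate | COC(=O)[C@](C)(OC(=O)c1c(C)cc(O[Si](C(C)C)(C(C)C)C(C)C)cc1OC)[C@H](O[Li])CC(=O)CCO[Si](C)(C)C(C)(C)C | intermediate (not isolated)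
19 | (1R,6R)-3-({[tert-butyl(dimethyl)silyl]oxy}methyl)-4,6-dihydroxy-1-methyl-2-oxocyclohex-3-en-1-yl 2-methoxy-6-methyl-4-[(triisopropylsilyl)oxy]benzoate | OC1=C(CO[Si](C)(C)C(C)(C)C)C(=O)[C@](C)(OC(=O)c2c(C)cc(O[Si](C(C)C)(C(C)C)C(C)C)cc2OC)[C@H](O)C1 | intermediate
20 | (1R,6R)-3-({[tert-butyl(dimethyl)silyl]oxy}methyl)-6-hydroxy-1-methyl-2-oxo-4-{[(trifluoromethyl)sulfonyl]oxy}cyclohex-3-en-1-yl 2-methoxy-6-methyl-4-[(triisopropylsilyl)oxy]benzoate | O=S(=O)(OC1=C(CO[Si](C)(C)C(C)(C)C)C(=O)[C@](C)(OC(=O)c2c(C)cc(O[Si](C(C)C)(C(C)C)C(C)C)cc2OC)[C@H](O)C1)C(F)(F)F | intermediate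
21 | (E)-1-bromoprop-1-ene | C/C=C/Br | starting material
22 | ethynyltrimethylsilane | C#C[Si](C)(C)C | starting material
23 | trimethyl[(3E)-pent-3-en-1-yn-1-yl]silane | C/C=C/C#C[Si](C)(C)C | intermediate
24 | (3E)-pent-3-en-1-yne | C/C=C/C#C | intermediate
25 | (1R,6R)-3-({[tert-butyl(dimethyl)silyl]oxy}methyl)-6-hydroxy-1-methyl-2-oxo-4-[(3E)-pent-3-en-1-yn-1-yl]cyclohex-3-en-1-yl 2-methoxy-6-methyl-4-[(triisopropylsilyl)oxy]benzoate | C/C=C/C#CC1=C(CO[Si](C)(C)C(C)(C)C)C(=O)[C@](C)(OC(=O)c2c(C)cc(O[Si](C(C)C)(C(C)C)C(C)C)cc2OC)[C@H](O)C1 | intermediate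
26 | (1R,6R)-6-hydroxy-3-(hydroxymethyl)-1-methyl-2-oxo-4-[(3E)-pent-3-en-1-yn-1-yl]cyclohex-3-en-1-yl 4-hydroxy-2-methoxy-6-methylbenzoate | C/C=C/C#CC1=C(CO)C(=O)[C@](C)(OC(=O)c2c(C)cc(O)cc2OC)[C@H](O)C1 | intermediate
27 | (6R,7R)-6-hydroxy-7-methyl-8-oxo-3-[(1E)-prop-1-en-1-yl]-5,6,7,8-tetrahydro-1H-isochromen-7-yl 4-hydroxy-2-methoxy-6-methylbenzoate | C/C=C/C1=CC2=C(CO1)C(=O)[C@](C)(OC(=O)c1c(C)cc(O)cc1OC)[C@H](O)C2 | target

**Step count and risks**
Total steps: 17. Longest linear sequence: 11 steps (5 → 6 → 8 → 9 → 12 → 13 → 14 → 19 → 20 → 25 → 26 → 27; steps 4–9, 11, 12, 15–17).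

Three steps most likely to fail:

1. Step 11. What may go wrong: reversal of the aldol addition on warming, transfer of the aroyl group to the neighbouring lithium alkoxide, approach of the enolate to the wrong face of the aldehyde, or loss of silanolate from the C8a enolate before it acylates. The fallback makes the two bonds one after the other and sets out from 16 and 14. Ketone 16 is converted (LiN(i-Pr)2, Me3SiCl, THF, −78 °C) into its kinetic silyl enol ether, [(4-{[tert-butyl(dimethyl)silyl]oxy}but-1-en-2-yl)oxy]trimethylsilane F1. Mukaiyama aldol addition of F1 to 14 with MgBr2·OEt2 (CH2Cl2, −78 °C), where the magnesium ion bridges the aldehyde and ester carbonyls, should give the neutral β-hydroxy ketone, methyl (2R,3R)-7-{[tert-butyl(dimethyl)silyl]oxy}-3-hydroxy-2-methyl-2-({2-methoxy-6-methyl-4-[(triisopropylsilyl)oxy]benzoyl}oxy)-5-oxoheptanoate F2. Silylation (Et3SiOTf, 2,6-lutidine) gives its 3-O-triethylsilyl ether F3, and Claisen cyclisation (LiN(SiMe3)2, THF, −78 → 0 °C) gives the 6-O-triethylsilyl ether of 19 F4. AcOH/THF/H2O then removes the secondary triethylsilyl group, and the sequence comes back to the route at 19.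

2. Step 17. What may go wrong: addition of the hydroxyl group to the nearer alkyne carbon (5-exo-dig) followed by aromatisation to a furan, or decomposition of the diene under the π-acid. The fallback sets out from 26 and fixes the site of C–O bond formation by conjugate addition. Et2NH (MeOH, 23 °C) should add in 1,6-fashion to the enynone at C3 and give the dienaminone, (1R,6R)-4-[(3E)-2-(diethylamino)penta-1,3-dien-1-yl]-6-hydroxy-3-(hydroxymethyl)-1-methyl-2-oxocyclohex-3-en-1-yl 4-hydroxy-2-methoxy-6-methylbenzoate F5. Brief treatment with AcOH in CH2Cl2 should let the hydroxymethyl oxygen displace diethylamine at C3 (addition–elimination, as in chromone formation from enaminones), and the sequence comes back to the route at 27.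

3. Step 7. What may go wrong: the hindered tertiary alkoxide may be too slow towards the di-ortho-substituted acyl chloride, so that self-condensation of the hydroxy ester takes over. The fallback sets out from 9 and makes the ester through a ketene. Commercial orsellinic acid is converted (acetone, (CF3CO)2O, CF3CO2H) into its acetonide, 7-hydroxy-2,2,5-trimethyl-4H-1,3-benzodioxin-4-one F6, which is silylated (i-Pr3SiCl, imidazole) to 2,2,5-trimethyl-7-[(triisopropylsilyl)oxy]-4H-1,3-benzodioxin-4-one F7. Irradiation of F7 (300 nm, CH2Cl2) in the presence of 9 should release a quinoketene that is trapped by the tertiary alcohol to give methyl (2R)-3-(benzyloxy)-2-({2-hydroxy-6-methyl-4-[(triisopropylsilyl)oxy]benzoyl}oxy)-2-methylpropanoate F8. O-Methylation of the remaining phenol (MeI, K2CO3, acetone) then brings the sequence back to the route at 12.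

**Further compounds**
F1 | step 11 | [(4-{[tert-butyl(dimethyl)silyl]oxy}but-1-en-2-yl)oxy]trimethylsilane | C=C(O[Si](C)(C)C)CCO[Si](C)(C)C(C)(C)C
F2 | step 11 | methyl (2R,3R)-7-{[tert-butyl(dimethyl)silyl]oxy}-3-hydroxy-2-methyl-2-({2-methoxy-6-methyl-4-[(triisopropylsilyl)oxy]benzoyl}oxy)-5-oxoheptanoate | COC(=O)[C@](C)(OC(=O)c1c(C)cc(O[Si](C(C)C)(C(C)C)C(C)C)cc1OC)[C@H](O)CC(=O)CCO[Si](C)(C)C(C)(C)C
F3 | step 11 | 3-O-triethylsilyl ether of F2 | COC(=O)[C@](C)(OC(=O)c1c(C)cc(O[Si](C(C)C)(C(C)C)C(C)C)cc1OC)[C@H](O[Si](CC)(CC)CC)CC(=O)CCO[Si](C)(C)C(C)(C)C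
F4 | step 11 | 6-O-triethylsilyl ether of 19 | OC1=C(CO[Si](C)(C)C(C)(C)C)C(=O)[C@](C)(OC(=O)c2c(C)cc(O[Si](C(C)C)(C(C)C)C(C)C)cc2OC)[C@H](O[Si](CC)(CC)CC)C1
F5 | step 17 | (1R,6R)-4-[(3E)-2-(diethylamino)penta-1,3-dien-1-yl]-6-hydroxy-3-(hydroxymethyl)-1-methyl-2-oxocyclohex-3-en-1-yl 4-hydroxy-2-methoxy-6-methylbenzoate | C/C=C/C(N(CC)CC)=CC1=C(CO)C(=O)[C@](C)(OC(=O)c2c(C)cc(O)cc2OC)[C@H](O)C1
F6 | step 7 | 7-hydroxy-2,2,5-trimethyl-4H-1,3-benzodioxin-4-one | Cc1cc(O)cc2OC(C)(C)OC(=O)c12
F7 | step 7 | 2,2,5-trimethyl-7-[(triisopropylsilyl)oxy]-4H-1,3-benzodioxin-4-one | Cc1cc(O[Si](C(C)C)(C(C)C)C(C)C)cc2OC(C)(C)OC(=O)c12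
F8 | step 7 | methyl (2R)-3-(benzyloxy)-2-({2-hydroxy-6-methyl-4-[(triisopropylsilyl)oxy]benzoyl}oxy)-2-methylpropanoate | COC(=O)[C@](C)(OC(=O)c1c(C)cc(O[Si](C(C)C)(C(C)C)C(C)C)cc1O)COCc1ccccc1
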